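**Assumption:** the target is taken as the open δ‑hydroxy‑ketone drawn. Germacrane locants are used throughout: C1 ketone, C4 (Me), C5 (OH), C6 (lactone O), C7, C8 (O‑methacrylate), C10 (Me, OAc), C11=C13H2, C12 lactone C=O. Target configuration: 4S, 5S, 6S, 7R, 8S, 10R.

## Retrosynthetic overview

1. Target ⇐ NAP removal, enone 1,4‑reduction, C10 acetylation ⇐ ten‑membered enone closed last by RCM at C2=C3.
2. RCM diene ⇐ C8 methacryloylation ⇐ indium Barbier union (C7–C8 bond) of bromomethyl‑butenolide **12** with aldehyde **21**; this creates the α‑methylene lactone and sets C7 and C8.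
3. **12** (C3–C7, C11–C13, C15) ⇐ Pd cyclocarbonylation of a (Z)‑iodoallylic alcohol ⇐ chelation‑controlled alkynylation (C6) ⇐ Brown crotylation (C4, C5).
4. **21** (C1, C2, C8–C10, C14) ⇐ vinyl ketone from a Weinreb amide ⇐ Evans Cu–box pyruvate aldol (C10).
5. Ring order: γ‑lactone (butenolide) first, carbocycle second.

## Route

### Butenolide fragment

**Step 1**
Reactants: **1** 2,2‑dimethoxyacetaldehyde (commercial aqueous solution, extracted, dried and distilled before use); **2** (E)‑but‑2‑ene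
Product: **3** (2S,3S)‑1,1‑dimethoxy‑3‑methylpent‑4‑en‑2‑ol
Conditions: **2**, n‑BuLi, KOt‑Bu, THF, −45 °C; (−)‑Ipc2BOMe, −78 °C; BF3·OEt2; **1**, −78 °C; then NaOH, H2O2
Reagents that add atoms: none (crotyl unit comes from **2**)
Why: Brown asymmetric crotylboration; the (E)‑crotyl‑Ipc2B reagent derived from (+)‑α‑pinene reacts through a closed chair, giving the anti C4‑Me/C5‑OH pair and, by reagent control of the aldehyde face, the (2S,3S) isomer.

**Step 2**
Reactants: **3**
Product: **4** 2‑({[(2S,3S)‑1,1‑dimethoxy‑3‑methylpent‑4‑en‑2‑yl]oxy}methyl)naphthalene (C5–O‑NAP ether)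
Conditions: NaH, 2‑(bromomethyl)naphthalene, TBAI (cat.), THF/DMF, 0 °C → rt
Reagents that add atoms: 2‑(bromomethyl)naphthalene, BrCc1ccc2ccccc2c1
Why: Williamson etherification; NAP chelates like benzyl (needed in Step 5), survives the acid of Step 3 and is removable oxidatively at the end.

**Step 3**
Reactants: **4**
Product: **5** (2S,3S)‑3‑methyl‑2‑(naphthalen‑2‑ylmethoxy)pent‑4‑enal
Conditions: TFA/H2O (1:1), CH2Cl2, 0 °C → rt; used at once
Reagents that add atoms: water, O
Why: Acid hydrolysis of the dimethyl acetal; the NAP ether and terminal alkene are acid‑stable, and immediate use limits epimerisation of the α‑alkoxy aldehyde.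

**Step 4**
Reactants: **6** prop‑2‑yn‑1‑ol
Product: **7** tert‑butyldimethyl(prop‑2‑yn‑1‑yloxy)silane
Conditions: TBSCl, imidazole, CH2Cl2, 0 °C → rt
Reagents that add atoms: TBSCl, CC(C)(C)[Si](C)(C)Cl
Why: Standard silylation; the protected oxygen cannot compete with the C6 hydroxyl as a directing group in Step 6.

**Step 5**
Reactants: **5**; **7**
Product: **8** (4S,5S,6S)‑1‑[(tert‑butyldimethylsilyl)oxy]‑6‑methyl‑5‑(naphthalen‑2‑ylmethoxy)oct‑7‑en‑2‑yn‑4‑ol
Conditions: **7**, n‑BuLi, THF, −78 °C; ZnBr2, Et2O, 0 °C; then **5**, −78 → −20 °C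
Reagents that add atoms: none
Why: Chelation‑controlled (Cram‑chelate) alkynylzinc addition; Zn bridges C=O and the α‑ONAP oxygen and the alkyne adds opposite the C4 side chain, giving the 5,6‑syn relationship (C6 = S), with the minor anti isomer removed by chromatography.

**Step 6**
Reactants: **8**
Product: **9** (2Z,4S,5S,6S)‑1‑[(tert‑butyldimethylsilyl)oxy]‑2‑iodo‑6‑methyl‑5‑(naphthalen‑2‑ylmethoxy)octa‑2,7‑dien‑4‑ol
Conditions: Red‑Al, THF, 0 °C → rt; EtOAc; then I2, THF, −78 → 0 °C
Reagents that add atoms: iodine, II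
Why: Hydroxyl‑directed trans‑hydroalumination of the propargylic alcohol puts Al on the distal carbon (C11), and iodinolysis with retention gives the vinyl iodide with I cis to the carbinol carbon; the low temperature avoids allene formation.

**Step 7**
Reactants: **9**
Product: **10** (5S)‑3‑{[(tert‑butyldimethylsilyl)oxy]methyl}‑5‑[(1S,2S)‑2‑methyl‑1‑(naphthalen‑2‑ylmethoxy)but‑3‑en‑1‑yl]furan‑2(5H)‑one
Conditions: PdCl2(PPh3)2 (5 mol %), CO (1 atm), i‑Pr2NEt, THF, 50 °C
Reagents that add atoms: carbon monoxide, [C-]#[O+]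
Why: Pd‑catalysed cyclocarbonylation; oxidative addition, CO insertion and capture of the acyl‑Pd by the cis C6–OH give the butenolide (C12 installed) without touching C6.

**Step 8**
Reactants: **10**
Product: **11** (5S)‑3‑(hydroxymethyl)‑5‑[(1S,2S)‑2‑methyl‑1‑(naphthalen‑2‑ylmethoxy)but‑3‑en‑1‑yl]furan‑2(5H)‑one
Conditions: HF·pyridine, THF/pyridine, 0 °C
Reagents that add atoms: none
Why: Mildly acidic fluoride desilylation of the primary TBS ether; it avoids basic conditions that could epimerise the butenolide γ‑centre (C6).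

**Step 9**
Reactants: **11**
Product: **12** (5S)‑3‑(bromomethyl)‑5‑[(1S,2S)‑2‑methyl‑1‑(naphthalen‑2‑ylmethoxy)but‑3‑en‑1‑yl]furan‑2(5H)‑one
Conditions: CBr4, PPh3, CH2Cl2, 0 °C
Reagents that add atoms: carbon tetrabromide, BrC(Br)(Br)Br
Why: Appel bromination of the primary allylic alcohol under neutral conditions; NAP ether, alkene and lactone are inert.

### Aldehyde fragment

**Step 10**
Reactants: **13** S‑ethyl ethanethioate
Product: **14** {[1‑(ethylsulfanyl)ethenyl]oxy}trimethylsilane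
Conditions: LDA, THF, −78 °C; TMSCl
Reagents that add atoms: TMSCl, C[Si](C)(C)Cl
Why: Kinetic enolisation and O‑silylation give the silyl ketene thioacetal needed for the Mukaiyama aldol.

**Step 11**
Reactants: **14**; **15** methyl 2‑oxopropanoate (methyl pyruvate)
Product: **16** methyl (2R)‑4‑(ethylsulfanyl)‑2‑hydroxy‑2‑methyl‑4‑oxobutanoate
Conditions: [Cu((R,R)‑t‑Bu‑box)](OTf)2 (10 mol %), THF, −78 °C; then 1 M HCl
Reagents that add atoms: none
Why: Evans Cu(II)–bis(oxazoline) Mukaiyama aldol; pyruvate chelates Cu and one ketone face is blocked by the t‑Bu group, and since the (S,S) catalyst is documented to give the (S) adduct, the (R,R) catalyst sets C10 as R.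

**Step 12**
Reactants: **16**
Product: **17** methyl (2R)‑2‑hydroxy‑2‑methyl‑4‑oxobutanoate
Conditions: Et3SiH, 10 % Pd/C, acetone, rt
Reagents that add atoms: none
Why: Fukuyama reduction; Pd inserts into the C–S bond and the silane delivers hydride, giving the aldehyde (C8) while the methyl ester and tertiary OH are untouched.

**Step 13**
Reactants: **17**
Product: **18** methyl (2R)‑2‑hydroxy‑4,4‑dimethoxy‑2‑methylbutanoate
Conditions: HC(OMe)3, MeOH, PPTS (cat.), rt
Reagents that add atoms: trimethyl orthoformate, COC(OC)OC; methanol, CO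
Why: Acid‑catalysed acetalisation masks the C8 aldehyde for the organomagnesium steps.

**Step 14**
Reactants: **18**
Product: **19** (2R)‑2‑hydroxy‑N,4,4‑trimethoxy‑N,2‑dimethylbutanamide
Conditions: MeNH(OMe)·HCl, i‑PrMgCl, THF, −20 → 0 °C
Reagents that add atoms: N,O‑dimethylhydroxylamine hydrochloride, CNOC.Cl
Why: Weinreb amidation of the ester by the magnesium amide; the α‑alkoxide assists and the acetal is base‑stable.

**Step 15**
Reactants: **19**
Product: **20** (4R)‑4‑hydroxy‑6,6‑dimethoxy‑4‑methylhex‑1‑en‑3‑one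
Conditions: CH2=CHMgBr (3.5 equiv), THF, −78 → 0 °C; inverse quench into cold aq. NH4Cl/AcOH
Reagents that add atoms: vinylmagnesium bromide, C=C[Mg]Br
Why: Weinreb ketone synthesis; the chelated tetrahedral intermediate prevents over‑addition and the acidic inverse quench stops the liberated amine from adding to the new vinyl ketone.

**Step 16**
Reactants: **20**
Product: **21** (3R)‑3‑hydroxy‑3‑methyl‑4‑oxohex‑5‑enal
Conditions: Amberlyst‑15, acetone/H2O (10:1), rt; used crude
Reagents that add atoms: water, O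
Why: Mild acetal hydrolysis; the tertiary β‑hydroxyl cannot dehydrate easily because the cation would sit α to the ketone.

### Union and endgame

**Step 17**
Reactants: **12**; **21**
Product: **22** (4R,5S)‑4‑[(1S,3R)‑1,3‑dihydroxy‑3‑methyl‑4‑oxohex‑5‑en‑1‑yl]‑5‑[(1S,2S)‑2‑methyl‑1‑(naphthalen‑2‑ylmethoxy)but‑3‑en‑1‑yl]‑3‑methylideneoxolan‑2‑one
Conditions: In powder, THF/H2O (3:1), rt
Reagents that add atoms: none
Why: Indium Barbier allylation (SE2′); the allylindium attacks the aldehyde through C7 in a Zimmerman–Traxler chair on the butenolide face anti to the C6 side chain (6,7‑trans lactone, C7 = R), the ring‑locked E‑type allyl geometry fixes C8 as S, and the aldehyde reacts in preference to the hindered ketone.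

**Step 18**
Reactants: **22**
Product: **23** C8 methacrylate of **22**: (1S,3R)‑3‑hydroxy‑3‑methyl‑1‑{(2S,3R)‑2‑[(1S,2S)‑2‑methyl‑1‑(naphthalen‑2‑ylmethoxy)but‑3‑en‑1‑yl]‑4‑methylidene‑5‑oxooxolan‑3‑yl}‑4‑oxohex‑5‑en‑1‑yl 2‑methylprop‑2‑enoate
Conditions: methacryloyl chloride, Et3N, DMAP (cat.), CH2Cl2, −20 → 0 °C
Reagents that add atoms: methacryloyl chloride, C=C(C)C(Cl)=O
Why: Acylation selects the secondary C8–OH over the tertiary C10–OH, and prompt esterification prevents 6,12→8,12 translactonisation or hemiketal formation with C1.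

**Step 19**
Reactants: **23**
Product: **24** (3aR,4S,6R,10S,11S,11aS)‑6‑hydroxy‑6,10‑dimethyl‑3‑methylidene‑11‑(naphthalen‑2‑ylmethoxy)‑2,7‑dioxo‑2,3,3a,4,5,6,7,10,11,11a‑decahydrocyclodeca[b]furan‑4‑yl 2‑methylprop‑2‑enoate (ten‑membered C1‑enone, C2=C3)
Conditions: Hoveyda–Grubbs II (10–15 mol %), 1,4‑benzoquinone (cat.), toluene (1 mM), 80 °C
Reagents that add atoms: none (ethylene lost)
Why: Ring‑closing metathesis between the vinyl ketone and the C4 vinyl group; the 1,1‑disubstituted electron‑poor exo‑methylene and methacrylate alkenes are poor metathesis partners, and the alkene geometry is irrelevant because it is reduced in Step 21.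

**Step 20**
Reactants: **24**
Product: **25** the C10 acetate of **24** (6‑acetyloxy in the cyclodeca[b]furan numbering)
Conditions: Ac2O, Et3N, DMAP, CH2Cl2, rt
Reagents that add atoms: acetic anhydride, CC(=O)OC(C)=O
Why: DMAP‑catalysed acetylation of the only free hydroxyl, the tertiary α‑ketol, with C5 still protected as the NAP ether.

**Step 21**
Reactants: **25**
Product: **26** (3aR,4S,6R,10S,11S,11aS)‑6‑(acetyloxy)‑6,10‑dimethyl‑3‑methylidene‑11‑(naphthalen‑2‑ylmethoxy)‑2,7‑dioxododecahydrocyclodeca[b]furan‑4‑yl 2‑methylprop‑2‑enoate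
Conditions: Pd(PPh3)4 (5 mol %), ZnCl2, Ph2SiH2, CHCl3, rt
Reagents that add atoms: none
Why: Keinan Pd(0)/silane/ZnCl2 conjugate reduction; this system 1,4‑reduces Lewis‑acid‑activated enones but is very sluggish toward unsaturated esters and lactones, so C2–C3 is saturated with no new stereocentre and the two ester‑conjugated methylenes remain.

**Step 22**
Reactants: **26**
Product: **27** Lychnostatin 1
Conditions: DDQ, CH2Cl2/pH 7 buffer (10:1), rt
Reagents that add atoms: none
Why: Oxidative cleavage of the NAP ether under neutral conditions frees the C5 hydroxyl without touching the electron‑poor alkenes, the esters or the ketone.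

## Compound list

1 | 2,2‑dimethoxyacetaldehyde | COC(OC)C=O | starting material
2 | (E)‑but‑2‑ene | C/C=C/C | starting material
3 | (2S,3S)‑1,1‑dimethoxy‑3‑methylpent‑4‑en‑2‑ol | COC(OC)[C@@H](O)[C@@H](C)C=C | intermediate
4 | 2‑({[(2S,3S)‑1,1‑dimethoxy‑3‑methylpent‑4‑en‑2‑yl]oxy}methyl)naphthalene | COC(OC)[C@@H](OCc1ccc2ccccc2c1)[C@@H](C)C=C | intermediate
5 | (2S,3S)‑3‑methyl‑2‑(naphthalen‑2‑ylmethoxy)pent‑4‑enal | O=C[C@@H](OCc1ccc2ccccc2c1)[C@@H](C)C=C | intermediate
6 | prop‑2‑yn‑1‑ol | C#CCO | starting material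
7 | tert‑butyldimethyl(prop‑2‑yn‑1‑yloxy)silane | C#CCO[Si](C)(C)C(C)(C)C | intermediate
8 | (4S,5S,6S)‑1‑[(tert‑butyldimethylsilyl)oxy]‑6‑methyl‑5‑(naphthalen‑2‑ylmethoxy)oct‑7‑en‑2‑yn‑4‑ol | CC(C)(C)[Si](C)(C)OCC#C[C@H](O)[C@@H](OCc1ccc2ccccc2c1)[C@@H](C)C=C | intermediate
9 | (2Z,4S,5S,6S)‑1‑[(tert‑butyldimethylsilyl)oxy]‑2‑iodo‑6‑methyl‑5‑(naphthalen‑2‑ylmethoxy)octa‑2,7‑dien‑4‑ol | CC(C)(C)[Si](C)(C)OC/C(I)=C/[C@H](O)[C@@H](OCc1ccc2ccccc2c1)[C@@H](C)C=C | intermediate
10 | (5S)‑3‑{[(tert‑butyldimethylsilyl)oxy]methyl}‑5‑[(1S,2S)‑2‑methyl‑1‑(naphthalen‑2‑ylmethoxy)but‑3‑en‑1‑yl]furan‑2(5H)‑one | CC(C)(C)[Si](C)(C)OCC3=C[C@H](OC3=O)[C@@H](OCc1ccc2ccccc2c1)[C@@H](C)C=C | intermediate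
11 | (5S)‑3‑(hydroxymethyl)‑5‑[(1S,2S)‑2‑methyl‑1‑(naphthalen‑2‑ylmethoxy)but‑3‑en‑1‑yl]furan‑2(5H)‑one | OCC3=C[C@H](OC3=O)[C@@H](OCc1ccc2ccccc2c1)[C@@H](C)C=C | intermediate
12 | (5S)‑3‑(bromomethyl)‑5‑[(1S,2S)‑2‑methyl‑1‑(naphthalen‑2‑ylmethoxy)but‑3‑en‑1‑yl]furan‑2(5H)‑one | BrCC3=C[C@H](OC3=O)[C@@H](OCc1ccc2ccccc2c1)[C@@H](C)C=C | intermediate
13 | S‑ethyl ethanethioate | CC(=O)SCC | starting material
14 | {[1‑(ethylsulfanyl)ethenyl]oxy}trimethylsilane | C=C(SCC)O[Si](C)(C)C | intermediate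
15 | methyl 2‑oxopropanoate | CC(=O)C(=O)OC | starting material
16 | methyl (2R)‑4‑(ethylsulfanyl)‑2‑hydroxy‑2‑methyl‑4‑oxobutanoate | COC(=O)[C@](C)(O)CC(=O)SCC | intermediate
17 | methyl (2R)‑2‑hydroxy‑2‑methyl‑4‑oxobutanoate | COC(=O)[C@](C)(O)CC=O | intermediate
18 | methyl (2R)‑2‑hydroxy‑4,4‑dimethoxy‑2‑methylbutanoate | COC(=O)[C@](C)(O)CC(OC)OC | intermediate
19 | (2R)‑2‑hydroxy‑N,4,4‑trimethoxy‑N,2‑dimethylbutanamide | CON(C)C(=O)[C@](C)(O)CC(OC)OC | intermediate
20 | (4R)‑4‑hydroxy‑6,6‑dimethoxy‑4‑methylhex‑1‑en‑3‑one | C=CC(=O)[C@](C)(O)CC(OC)OC | intermediate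
21 | (3R)‑3‑hydroxy‑3‑methyl‑4‑oxohex‑5‑enal | C=CC(=O)[C@](C)(O)CC=O | intermediate
22 | Barbier adduct (seco‑germacranolide diol, name in Step 17) | C=CC(=O)[C@](C)(O)C[C@H](O)[C@H]3C(=C)C(=O)O[C@@H]3[C@@H](OCc1ccc2ccccc2c1)[C@@H](C)C=C | intermediate
23 | C8 methacrylate of 22 (name in Step 18) | C=CC(=O)[C@](C)(O)C[C@H](OC(=O)C(C)=C)[C@H]3C(=C)C(=O)O[C@@H]3[C@@H](OCc1ccc2ccccc2c1)[C@@H](C)C=C | intermediate
24 | ten‑membered enone, C10–OH, C5–ONAP (name in Step 19) | O=C4C=C[C@H](C)[C@H](OCc1ccc2ccccc2c1)[C@H]3OC(=O)C(=C)[C@@H]3[C@@H](OC(=O)C(C)=C)C[C@@]4(C)O | intermediate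
25 | C10 acetate of 24 | O=C4C=C[C@H](C)[C@H](OCc1ccc2ccccc2c1)[C@H]3OC(=O)C(=C)[C@@H]3[C@@H](OC(=O)C(C)=C)C[C@@]4(C)OC(C)=O | intermediate
26 | 5‑O‑NAP Lychnostatin 1 (name in Step 21) | O=C4CC[C@H](C)[C@H](OCc1ccc2ccccc2c1)[C@H]3OC(=O)C(=C)[C@@H]3[C@@H](OC(=O)C(C)=C)C[C@@]4(C)OC(C)=O | intermediate
27 | Lychnostatin 1 | C=C(C)C(=O)O[C@H]1C[C@@](C)(OC(C)=O)C(=O)CC[C@H](C)[C@H](O)[C@H]2OC(=O)C(=C)[C@@H]21 | target

## Summary

Total steps: 22.
Longest linear sequence: 14 (Steps 1–3, 5–9, 17–22). The aldehyde branch is 7 steps before the union and the alkyne side branch is 1 step.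

Three steps most likely to fail, with fallbacks:

1. **Step 19, RCM to the ten‑membered enone** (oligomerisation, ring strain, olefin migration). Fallback: change the ring‑closing bond. Join the halves first at C2–C3 by cross‑metathesis of vinyl ketone **20** with butenolide **10**, reduce the enone before any exo‑methylene exists, then convert to the bromide/aldehyde and close the ring by an intramolecular In or CrCl2 Barbier allylation (C7–C8).

2. **Step 21, chemoselective 1,4‑reduction** (the α‑methylene lactone or methacrylate may also be reduced). Fallback: mask the α‑methylene lactone of **22** as its dimethylamine Michael adduct and postpone C8 acylation. Carry out RCM as the ammonium salt, hydrogenate C2=C3 with H2/Pd, then methacryloylate and regenerate the methylene by MeI quaternisation and NaHCO3 elimination.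

3. **Step 17, indium Barbier union** (labile β‑hydroxy aldehyde/vinyl ketone **21**; free β‑OH could erode diastereocontrol). Fallback: use a robust aldehyde partner with C10–OH silylated and C1 carried as a TES‑protected vinyl carbinol. Do the union and RCM on the allylic silyl ether, then unmask and oxidise C1 (DMP) to the enone before Steps 20–22.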